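If two Z and one J go into each Q, as the proposed steps Z <-> L, L + J <-> G and L + G -> Q add up to, then the J charged caps Q. I called twice the J charge over the Z charge the J cap, 260% for the flask: the Q, in percent of the Z charged, that the J can pay for.

| flask | Z | J | remark | time |
|---|---|---|---|---|
| theta | 0.50 M | 0.33 M | run made earlier |  |
| zeta | 0.50 M | 0.49 M | run made earlier |  |
| delta | 0.75 M | 0.65 M | run made earlier |  |
| flask | 0.50 M | 0.650 M |  | 8.0 d |

| run | time / d | Z / % | Q / % | G / % |
|---|---|---|---|---|
| theta | 0.417 | 24.0 | 73.5 | 0.4 |
| theta | 0.625 | 0.8 | 99.6 | 0.6 |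
| theta | 0.833 | 0 | 99.7 | 0 |
| theta | 1.25 | 0.4 | 100.0 | 0.2 |
| theta | 2.08 | 0 | 100.1 | 0 |
| theta | 3.00 | 0 | 99.8 | 0 |
| theta | 5.00 | 0 | 100.0 | 0 |
| zeta | 0.250 | 48.3 | 50.2 | 1.6 |
| zeta | 0.833 | 0.3 | 99.6 | 0 |
| zeta | 1.25 | 0.4 | 99.3 | 0 |
| zeta | 2.08 | 0 | 100.3 | 0 |
| zeta | 3.00 | 0.6 | 99.6 | 0 |
| zeta | 4.00 | 0 | 100.1 | 0.3 |
| zeta | 5.00 | 0 | 99.4 | 0 |
| delta | 0.417 | 39.8 | 57.9 | 0.7 |
| delta | 1.25 | 0 | 99.8 | 0 |
| delta | 2.00 | 0 | 100.5 | 0 |
| delta | 3.00 | 0.6 | 100.3 | 0 |
| delta | 5.00 | 0 | 100.4 | 0 |

(readings scatter by 0.3 percentage points)

- a species is counted by the Z in it: one Q counts as two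
- given per volume of solution although it is solid: Z
- steps that have been proposed: Z <-> L; L + J <-> G; L + G -> Q
- at the start none of Z is in solution
- what has only dissolved of Z counts as not reacted
- the reaction counts as stopped when no species that holds the Z changes by six tenths of a point or more over the second half of the time

- which holds at 8.0 d: what has brought the reaction to rest, or that it has not come to rest (for what has run out or reacted, a solid counts together with what of it has only dissolved) (it is still moving / J has run out first / all of Z has reacted / forward and back rates have come level)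
- part of the Z that has turned into other species by 8.0 d (what has only dissolved does not count)
- the Q standing at 8.0 d, as a percentage of the Z charged

I solved the main step at both ends. With a cap below 100%, J is the limiting reagent and Q at the end of the reaction equals the cap. With a cap above it, Z limits and Q at the end equals 100%. So Q at the end is the smaller of the two, and for the flask that gave 100%. The theta run, with a cap of 132%, read 100.0% of Q at 5.00 d.

Next I added the step that makes G, which lets Z wait outside Q. The zeta run read G at 1.6% after 0.250 d and lower, at 0%, after 2.08 d, so I took nothing off the end value.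

Last I added the solid. Up to the first theta reading, Z fell on average by about 0.911 M/d. At that rate I estimated that the Z in the flask lasts about 0.549 d, far shorter than 8.0 d. My number stayed at 100%.

The forecast said that all of Z has reacted, with conversion 100% (99% to 100%) and Q 100% (96% to 100%). Its ground was: “Q is irreversible, so I expect completion within about a day”. My Q and its Q agreed.

In the flask, all of Z has reacted, with Q >99.9% and conversion >99.9% at 8.0 d.

    Z ⇌ L, rate k1*(cs1 - [L]) while solid is left; crystals form when [L] > cs1 (solubility = 26.0 mM, k = 0.0390 /min)
    L + J ⇌ G (K = 1.70 /M, k = 1.60 /M/min)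
    L + G → Q (k = 9.30 /M/min)

J in the flask stood at 61.5% of its charge at 8.00 d, and one minus the inverse of the cap gives 61.5%. A neighbouring flask, charged the same but with 0.16 M of J, has a cap of 64.0%, so the cap is now the smaller value. That neighbour gave 64.0% of Q at 8.00 d. Its J stood at 0% of its charge, and 36% of its Z remained, solid or dissolved.

Readings and results stem from a simulated flask from invented constants; noise was put on by code.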